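## Retrosynthetic overview

1. Eudesmane numbering is used: ring A is C1–C5 and C10, ring B is C5–C10, C14 sits on C10, C15 on C4, and C11–C13 on C7. Late disconnections: C7–OOH by a singlet-oxygen ene reaction on the 7(11)-en-8-one, C7–C11 by alkylating a regiodefined Δ7 silyl enol ether with an acetone ketal, and both esters from a 3α,4α-diol.
2. Ring A editing: C3–OH comes from a C3 ketone. The C4–OH and the C15 methyl come from a 4-methylene-3-ketone by reductive α-hydroxylation. The 1-en-3-one comes from a 3-methoxy-2-en-1-one by reduction and hydrolysis, which expels the C1 oxygen. C15 comes from a C4 ketone by methylenation.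
3. Key disconnection: C5–C6 and C9–C10 are cut together. The forward reaction is a catalytic enantioselective Diels–Alder reaction of 2-(triisopropylsilyloxy)butadiene (C6–C9) with 2-methoxy-5-methyl-1,4-benzoquinone (ring A plus C14).
4. Enabling feature: ring B is a cyclohexanone whose C8 carbonyl stands 1,5 to the C4 oxygen along C8–C9–C10–C5–C4, and ring A carries vicinal oxygens at C3/C4 and nothing at C1/C2. Ring B therefore maps onto a 2-oxydiene. Ring A maps onto a methoxy-p-quinone whose C4 carbonyl makes the methyl-bearing C10 the electrophilic end of C5=C10, and whose C1 carbonyl is a removable activator.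
5. Ring order: ring A is bought as the quinone and ring B is closed in the key step. C10 is set by the catalyst; C5 (equilibration), C4, C3 and C7 (substrate control in the rigid trans-decalin) are relayed from it.

Key step: step 2

Assumption: the facial sense of the BINOL–Ti catalyst on the chelated quinone cannot be predicted with certainty. The route is written for the ligand enantiomer that gives 4.

## Route

Step 1
Reactants: 1 methyl vinyl ketone
Product: 2 2-(triisopropylsilyloxy)buta-1,3-diene
Conditions: TIPSOTf, Et3N, Et2O, 0 °C → rt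
Reagents that add atoms: triisopropylsilyl triflate, CC(C)[Si](C(C)C)(C(C)C)OS(=O)(=O)C(F)(F)F
Why: Soft enolisation, in which the silyl triflate activates the carbonyl oxygen and the amine removes a methyl proton, should give the cross-conjugated 2-silyloxydiene (silyl enol ether formation) without forming a stereocentre.

Step 2
Reactants: 2 2-(triisopropylsilyloxy)buta-1,3-diene; 3 2-methoxy-5-methyl-1,4-benzoquinone
Product: 4 (4aR,8aS)-2-methoxy-4a-methyl-6-(triisopropylsilyloxy)-4a,5,8,8a-tetrahydronaphthalene-1,4-dione (cis-fused; 5β-H, 10β-CH3 in eudesmane numbering)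
Conditions: BINOL–TiCl2 [from the appropriate BINOL enantiomer and TiCl2(Oi-Pr)2] (30 mol %), PhMe, −60 → −10 °C
Reagents that add atoms: none
Why: This is a normal-electron-demand, concerted but asynchronous [4+2] cycloaddition (Diels–Alder reaction) in which the Ti(IV) centre is held as a five-membered chelate by the C4 carbonyl oxygen and the C3 methoxy oxygen of 3, so that C4=O becomes the controlling acceptor and C10 its β-carbon. The closest known reaction types are the BINOL–TiCl2-catalysed enantioselective Diels–Alder reaction of methoxy-substituted p-benzoquinones with 2-silyloxydienes and the SnCl4- or TiCl4-chelated cycloadditions of this same quinone with alkylbutadienes. Ring B is the only ring closed, by suprafacial–suprafacial union of C6 and C9 of the diene with C5 and C10 of the quinone, with C9–C10 bond formation running ahead of C5–C6. C10 is set in the absolute sense by the ligand, which should leave only the α face of the chelated quinone open, and C5 follows as its cis partner because addition to the ring alkene is suprafacial (it is corrected in step 3). Three selectivities are needed: site selectivity for C5=C10 over C2=C3, secured by the methoxy donor on C2=C3; orientation, secured by matching the most nucleophilic diene terminus (the CH2 next to C–OSi, the future C9) with C10, because the C1 carbonyl is weakened as a vinylogous ester; and facial selectivity, which rests on the rigid chelate. From two flat achiral compounds the step should deliver the whole decalin, the quaternary carbon, the C8 oxygen as a regiodefined Δ7 enol ether, and oxygens at C3 and C4.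

Step 3
Reactants: 4 cis-fused adduct
Product: 5 (4aR,8aR)-2-methoxy-4a-methyl-6-(triisopropylsilyloxy)-4a,5,8,8a-tetrahydronaphthalene-1,4-dione (trans-fused; 5α-H, 10β-CH3)
Conditions: basic Al2O3, CH2Cl2, rt
Reagents that add atoms: none
Why: Base-mediated epimerisation through the C4 enolate (thermodynamic control) should favour the trans-fused isomer, because C5 is the only enolisable position, quaternary C10 blocks aromatisation, and the sp2 atoms C1–C4 and C8 remove all but one syn-axial contact of the axial C10 methyl.

Step 4
Reactants: 5 trans-fused enedione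
Product: 7 3-methoxy-8-(triisopropylsilyloxy)-11,12,13-trinoreudesma-2,4(15),7-trien-1-one (5α-H; 10β-CH3), via C4 β-hydroxysilane 6 (not isolated)
Conditions: TMSCH2Li, CeCl3, THF, −78 °C; H2O; crude, KH, THF, 0 °C → rt
Reagents that add atoms: (trimethylsilyl)methyllithium, [Li]C[Si](C)(C)C
Why: In this cerium-modified Peterson olefination the weakly basic organocerium reagent should add 1,2 to the C4 ketone without enolising C5 (C1 is a vinylogous ester carbonyl next to quaternary C10 and stays untouched), and the carbinol centre formed by α-face attack is erased when the potassium alkoxide loses silanolate by syn elimination.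

Step 5
Reactants: 7 4-methylene vinylogous ester
Product: 9 8-(triisopropylsilyloxy)-11,12,13-trinoreudesma-1,4(15),7-trien-3-one (5α-H; 10β-CH3), via C1 allylic alcohol 8 (not isolated)
Conditions: DIBAL-H, PhMe, −78 → 0 °C; then aq oxalic acid, THF, 0 °C
Reagents that add atoms: water, O
Why: In this Stork–Danheiser-type transposition, 1,2-reduction of the vinylogous ester and mild acid hydrolysis of the 3-methoxy allylic alcohol through the C1–C3 oxocarbenium ion should move the carbonyl to C3 and expel the C1 oxygen, while the much less basic TIPS enol ether survives and no stereocentre is set.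

Step 6
Reactants: 9 cross-conjugated dienone
Product: 11 4α-hydroxy-8-(triisopropylsilyloxy)-11,12,13-trinoreudesma-1,7-dien-3-one (4β-CH3; 5α-H; 10β-CH3), via 4α-hydroperoxide 10 (not isolated)
Conditions: Mn(dpm)3 (10 mol %), PhSiH3, O2 (1 atm), i-PrOH–CH2Cl2, 0 °C; then P(OEt)3
Reagents that add atoms: dioxygen, O=O
Why: In this Mukaiyama-type hydrogen-atom-transfer reductive α-hydroxylation of an enone, the Mn hydride should deliver H to the unhindered terminal C15 faster than to the neopentyl-flanked C1=C2 or the hindered enol ether, and the planar tertiary C4 radical is trapped by O2 on the α face, anti to the pseudo-axial C10 methyl, which sets C4 (4α-O, 4β-CH3) before the phosphite reduces the O–O bond.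

Step 7
Reactants: 11 4α-hydroxy enone
Product: 12 4α-hydroxy-8-(triisopropylsilyloxy)-11,12,13-trinoreudesm-7-en-3-one
Conditions: H2 (1 atm), Pd/C, EtOAc, rt
Reagents that add atoms: none
Why: In this heterogeneous catalytic hydrogenation the cis-disubstituted enone alkene should be saturated much faster than the trisubstituted, TIPS-shielded enol ether, and no stereocentre is formed.

Step 8
Reactants: 12 α-hydroxy ketone
Product: 13 8-(triisopropylsilyloxy)-11,12,13-trinoreudesm-7-ene-3α,4α-diol
Conditions: L-Selectride (3 equiv), THF, −78 °C; H2O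
Reagents that add atoms: none
Why: In this substrate-controlled ketone reduction with a bulky trialkylborohydride the axial trajectory (α face, 1α-H and 5α-H) is closed to the reagent, so hydride should arrive along the equatorial trajectory and give the axial 3α-alcohol, cis to the 4α-hydroxyl.

Step 9
Reactants: 13 3α,4α-diol; 14 angelic acid
Product: 16 3α-angeloyloxy-8-(triisopropylsilyloxy)-11,12,13-trinoreudesm-7-en-4α-ol, via angelic 2,4,6-trichlorobenzoic anhydride 15 (not isolated)
Conditions: 14, 2,4,6-Cl3C6H2COCl, Et3N, PhMe, rt; then 13, 75 °C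
Reagents that add atoms: 2,4,6-trichlorobenzoyl chloride, O=C(Cl)c1c(Cl)cc(Cl)cc1Cl (its atoms stay in 15 only, none in 16)
Why: Yamaguchi-type mixed-anhydride esterification without a nucleophilic catalyst is the standard way to transfer an angeloyl group without Z-to-E isomerisation, and only the secondary 3α-hydroxyl should react because the tertiary C4 hydroxyl is too hindered.

Step 10
Reactants: 16 3-angelate 4-ol
Product: 17 4α-acetoxy-3α-angeloyloxy-8-(triisopropylsilyloxy)-11,12,13-trinoreudesm-7-ene
Conditions: Ac2O, Et3N, DMAP, CH2Cl2, 40 °C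
Reagents that add atoms: acetic anhydride, CC(=O)OC(C)=O
Why: DMAP-catalysed acyl transfer (Steglich-type acetylation) should acetylate the remaining equatorial tertiary alcohol under basic, non-aqueous conditions, so the enol ether and the angelate geometry persist and no stereocentre is touched.

Step 11
Reactants: 17 diester silyl enol ether
Product: 19 4α-acetoxy-3α-angeloyloxyeudesm-7(11)-en-8-one (4-O-acetylcuauhtemone), via β-methoxy ketone 18 (not isolated)
Conditions: Me2C(OMe)2, TMSOTf (20 mol %), CH2Cl2, −78 °C; Et3N quench; crude, DBU, PhMe, 80 °C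
Reagents that add atoms: 2,2-dimethoxypropane, COC(C)(C)OC
Why: Mukaiyama aldol-type alkylation of the enol silane with the oxocarbenium ion of the ketal is regiospecific for C7 because the Δ7 position of the enol ether was fixed in step 2, and the following E1cB loss of methanol can only involve the C11 methoxy group and erases the transient C7 centre.

Step 12
Reactants: 19 4-O-acetylcuauhtemone
Product: 20 4α-acetoxy-3α-angeloyloxy-7α-hydroperoxyeudesm-11-en-8-one, (3R,4S,5R,7S,10R), CNP0360871.1
Conditions: O2, tetraphenylporphyrin (cat.), visible light, CH2Cl2, 0 °C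
Reagents that add atoms: dioxygen, O=O
Why: In this Schenck ene reaction of singlet oxygen with the s-cis tetrasubstituted enone, the β face and its axial 6β-H lie in the cleft between the axial C10 and C4 methyls, while on the α face the only allylic C–H bonds aligned with the π system belong to the isopropylidene methyls (6α-H is equatorial), so oxygen should bond to C7 from the α face with shift of the alkene to C11=C12, and the electron-poor angelate alkene reacts far more slowly.

## Compound list

1 | methyl vinyl ketone | C=CC(C)=O | starting material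
2 | 2-(triisopropylsilyloxy)buta-1,3-diene | C=CC(=C)O[Si](C(C)C)(C(C)C)C(C)C | intermediate
3 | 2-methoxy-5-methyl-1,4-benzoquinone | COC1=CC(=O)C(C)=CC1=O | starting material
4 | cis-fused Diels–Alder adduct (5β-H, 10β-CH3) | C1[C@H]2[C@](C)(C(=O)C=C(OC)C2=O)CC(O[Si](C(C)C)(C(C)C)C(C)C)=C1 | intermediate
5 | trans-fused enedione (5α-H, 10β-CH3) | C1[C@@H]2[C@](C)(C(=O)C=C(OC)C2=O)CC(O[Si](C(C)C)(C(C)C)C(C)C)=C1 | intermediate
6 | C4 β-hydroxysilane (4β-OH, 4α-CH2SiMe3 expected; centre erased) | C1[C@@H]2[C@](C)(C(=O)C=C(OC)[C@@]2(O)C[Si](C)(C)C)CC(O[Si](C(C)C)(C(C)C)C(C)C)=C1 | intermediate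
7 | 3-methoxy-8-(triisopropylsilyloxy)-11,12,13-trinoreudesma-2,4(15),7-trien-1-one | C1[C@@H]2[C@](C)(C(=O)C=C(OC)C2=C)CC(O[Si](C(C)C)(C(C)C)C(C)C)=C1 | intermediate
8 | C1 allylic alcohol of 7 (C1 configuration inconsequential) | C1[C@@H]2[C@](C)(C(O)C=C(OC)C2=C)CC(O[Si](C(C)C)(C(C)C)C(C)C)=C1 | intermediate
9 | 8-(triisopropylsilyloxy)-11,12,13-trinoreudesma-1,4(15),7-trien-3-one | C1[C@@H]2[C@](C)(C=CC(=O)C2=C)CC(O[Si](C(C)C)(C(C)C)C(C)C)=C1 | intermediate
10 | 4α-hydroperoxy-8-(triisopropylsilyloxy)-11,12,13-trinoreudesma-1,7-dien-3-one | C1[C@@H]2[C@](C)(C=CC(=O)[C@@]2(C)OO)CC(O[Si](C(C)C)(C(C)C)C(C)C)=C1 | intermediate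
11 | 4α-hydroxy-8-(triisopropylsilyloxy)-11,12,13-trinoreudesma-1,7-dien-3-one | C1[C@@H]2[C@](C)(C=CC(=O)[C@@]2(C)O)CC(O[Si](C(C)C)(C(C)C)C(C)C)=C1 | intermediate
12 | 4α-hydroxy-8-(triisopropylsilyloxy)-11,12,13-trinoreudesm-7-en-3-one | C1[C@@H]2[C@](C)(CCC(=O)[C@@]2(C)O)CC(O[Si](C(C)C)(C(C)C)C(C)C)=C1 | intermediate
13 | 8-(triisopropylsilyloxy)-11,12,13-trinoreudesm-7-ene-3α,4α-diol | C1[C@@H]2[C@](C)(CC[C@@H](O)[C@@]2(C)O)CC(O[Si](C(C)C)(C(C)C)C(C)C)=C1 | intermediate
14 | angelic acid, (Z)-2-methylbut-2-enoic acid | OC(=O)/C(C)=C\C | starting material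
15 | angelic 2,4,6-trichlorobenzoic anhydride | O=C(OC(=O)/C(C)=C\C)c1c(Cl)cc(Cl)cc1Cl | intermediate
16 | 3α-angeloyloxy-8-(triisopropylsilyloxy)-11,12,13-trinoreudesm-7-en-4α-ol | C1[C@@H]2[C@](C)(CC[C@@H](OC(=O)/C(C)=C\C)[C@@]2(C)O)CC(O[Si](C(C)C)(C(C)C)C(C)C)=C1 | intermediate
17 | 4α-acetoxy-3α-angeloyloxy-8-(triisopropylsilyloxy)-11,12,13-trinoreudesm-7-ene | C1[C@@H]2[C@](C)(CC[C@@H](OC(=O)/C(C)=C\C)[C@@]2(C)OC(C)=O)CC(O[Si](C(C)C)(C(C)C)C(C)C)=C1 | intermediate
18 | 4α-acetoxy-3α-angeloyloxy-11-methoxyeudesman-8-one (C7 epimers, both converge) | COC(C)(C)C1C[C@@H]2[C@](C)(CC[C@@H](OC(=O)/C(C)=C\C)[C@@]2(C)OC(C)=O)CC1=O | intermediate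
19 | 4α-acetoxy-3α-angeloyloxyeudesm-7(11)-en-8-one | CC(C)=C1C[C@@H]2[C@](C)(CC[C@@H](OC(=O)/C(C)=C\C)[C@@]2(C)OC(C)=O)CC1=O | intermediate
20 | 4α-acetoxy-3α-angeloyloxy-7α-hydroperoxyeudesm-11-en-8-one | C=C(C)[C@@]1(OO)C[C@@H]2[C@](C)(CC[C@@H](OC(=O)/C(C)=C\C)[C@@]2(C)OC(C)=O)CC1=O | target

## Step count and risks

Total step count: 12. Longest linear sequence: 12 steps (1 → 20). Quinone 3 enters at step 2 and angelic acid 14 at step 9.

**Step 2.**
- What may go wrong: facial discrimination by the chiral titanium chelate may be insufficient. Monodentate binding at the more basic C1 carbonyl may compete and reverse the orientation. The methyl-bearing alkene may also react too slowly at low temperature.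
- Fallback (resolution instead of catalysis), from 2 and 3:
  - The achiral chelating Lewis acid SnCl4 (CH2Cl2, −78 °C) keeps the chelate-controlled orientation. It should give the cis adduct as the racemate, that is 4 together with the enantiomer of the cis adduct F1.
  - Basic alumina then gives 5 together with the enantiomer of the trans enedione F2.
  - Preparative chromatography on a chiral stationary phase separates the two. The route is rejoined at 5.

**Step 12.**
- What may go wrong: singlet oxygen may attack the β face and abstract the axial 6β-hydrogen, which is the geminal mode usual for enones. Facial selectivity at C7 may be poor. Turnover may be slow enough for the angelate alkene or the product hydroperoxide to be consumed.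
- Fallback (the oxygen acceptor becomes an enol silane instead of the enone), from 19:
  - Soft γ-enolisation with TMSOTf and Et3N (CH2Cl2, 0 °C) is possible because C9 is neopentyl and hindered. It gives the extended 8-trimethylsilyloxy-7,11-diene F3.
  - Singlet oxygen (tetraphenylporphyrin, light, CH2Cl2, −78 °C) should attack the nucleophilic C7 axially from the α face with silyl migration to the peroxide oxygen. This is the known silatropic ene reaction of silyl enol ethers, and it gives the 7α-trimethylsilylperoxy ketone F4.
  - Brief methanolysis at 0 °C frees the hydroperoxide. The route is rejoined at 20.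

**Step 11.**
- What may go wrong: the hindered TIPS enol ether may be protodesilylated faster than the C7–C11 bond forms, or the tertiary β-methoxy ketone may lose methanol only sluggishly.
- Fallback (metal enolate aldol instead of enol silane alkylation), from 17:
  - TBAF buffered with AcOH (THF, 0 °C) gives the free 8-ketone F5.
  - LiHMDS (THF, −78 °C) should enolise it towards C7, because C9 is neopentyl and the ketone is more acidic than the two esters.
  - Transmetalation with ZnCl2 and addition of acetone give the 11-hydroxy aldol F6.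
  - MsCl and Et3N convert it into the 11-mesylate F7, which DBU eliminates. The route is rejoined at 19.

## Further compounds

F1 | step 2 | enantiomer of the cis adduct | C1[C@@H]2[C@@](C)(C(=O)C=C(OC)C2=O)CC(O[Si](C(C)C)(C(C)C)C(C)C)=C1
F2 | step 2 | enantiomer of the trans enedione | C1[C@H]2[C@@](C)(C(=O)C=C(OC)C2=O)CC(O[Si](C(C)C)(C(C)C)C(C)C)=C1
F3 | step 12 | 4α-acetoxy-3α-angeloyloxy-8-(trimethylsilyloxy)eudesma-7,11-diene | C=C(C)C=1C[C@@H]2[C@](C)(CC[C@@H](OC(=O)/C(C)=C\C)[C@@]2(C)OC(C)=O)CC=1O[Si](C)(C)C
F4 | step 12 | 4α-acetoxy-3α-angeloyloxy-7α-(trimethylsilylperoxy)eudesm-11-en-8-one | C=C(C)[C@@]1(OO[Si](C)(C)C)C[C@@H]2[C@](C)(CC[C@@H](OC(=O)/C(C)=C\C)[C@@]2(C)OC(C)=O)CC1=O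
F5 | step 11 | 4α-acetoxy-3α-angeloyloxy-11,12,13-trinoreudesman-8-one | C1C[C@@H]2[C@](C)(CC[C@@H](OC(=O)/C(C)=C\C)[C@@]2(C)OC(C)=O)CC1=O
F6 | step 11 | 4α-acetoxy-3α-angeloyloxy-11-hydroxyeudesman-8-one (7α-H) | CC(C)(O)[C@H]1C[C@@H]2[C@](C)(CC[C@@H](OC(=O)/C(C)=C\C)[C@@]2(C)OC(C)=O)CC1=O
F7 | step 11 | 4α-acetoxy-3α-angeloyloxy-11-(methanesulfonyloxy)eudesman-8-one (7α-H) | CS(=O)(=O)OC(C)(C)[C@H]1C[C@@H]2[C@](C)(CC[C@@H](OC(=O)/C(C)=C\C)[C@@]2(C)OC(C)=O)CC1=O
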